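**Retrosynthetic overview**
1. The central cyclohexene is opened by a retro-Diels–Alder into two identical spiro-monomers; this ring is formed last.
2. In the monomer, the C1 carbinol comes from a hydroxyl-directed ketone reduction, the tetrasubstituted enal from a Dauben–Babler transposition, and the triene arm from Pd α-alkenylation of the C1 ketone with a (Z)-bromotriene made from 6-methylhept-5-en-2-one.
3. The C10 chain comes from aldol condensation/hydrogenation; the C6 carbinol from a chelation-controlled MeMgBr addition to a dienone.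
4. Key step: enantioselective oxidative dearomatisation with semipinacol ring expansion of 2-(1-hydroxycyclobutyl)-4-methoxyphenol. The six-membered ring (from the arene) and the cyclopentanone (from the cyclobutanol) are formed together with the spiro centre.
5. The arene comes from 4-methoxyphenol and cyclobutanone.

Assumption: the SMILES defines the target; spiro[4.5]decane numbering is used (C1 = O-bearing carbon of ring B next to spiro C5, C2 = side-chain carbon, C6 = C(CH3)(O), C9 = enal-bearing carbon, C10 = chain-bearing carbon; ring A = six-membered, ring B = five-membered).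

**Route**

Step 1
Reactants: 1 4-methoxyphenol
Product: 2 2-bromo-4-methoxyphenol
Conditions: N-bromosuccinimide (1.0 equiv), CH2Cl2, 0 °C
Reagents that add atoms: N-bromosuccinimide, O=C1CCC(=O)N1Br
Why: Electrophilic aromatic bromination ortho to the hydroxyl group, the stronger activating substituent; no stereocentre.

Step 2
Reactants: 2 2-bromo-4-methoxyphenol; 3 cyclobutanone
Product: 5 2-(1-hydroxycyclobutyl)-4-methoxyphenol, via dilithio phenoxide 4 (not isolated)
Conditions: n-BuLi (2.2 equiv), THF, −78 → 0 °C; 3, −78 °C; then H2O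
Reagents that add atoms: none
Why: O–H deprotonation then bromine–lithium exchange gives an ortho-lithiated phenoxide that adds 1,2 to the strained ketone; the carbinol carbon is not stereogenic.

Step 3 (key step)
Reactants: 5 2-(1-hydroxycyclobutyl)-4-methoxyphenol
Product: 6 (5S)-9-methoxyspiro[4.5]deca-7,9-diene-1,6-dione
Conditions: C2-symmetric 2,6-bis[1-(mesitylamino)-1-oxopropan-2-yloxy]iodobenzene (10 mol %), mCPBA (1.3 equiv), CH2Cl2/(CF3)2CHOH 4:1, 4 Å MS, −20 °C
Reagents that add atoms: none
Why: Proposed new method: the phenol binds the chiral aryl-λ3-iodane (trivalent iodine) formed in situ, O–I heterolysis develops positive charge at the cyclobutanol-bearing ortho carbon, and one of the two enantiotopic cyclobutane C–C bonds migrates to it (semipinacol ring expansion driven by strain release and C=O formation), which destroys aromaticity, breaks the mirror symmetry of 5 and sets the spiro centre (5S) under control of the iodane (catalyst enantiomer chosen accordingly); closest known reaction types are the catalytic enantioselective oxidative ortho-spirolactonisation of phenols with chiral iodoarenes (Kita-type dearomatisation) and semipinacol ring expansions of 1-hydroxycyclobutyl cations.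

Step 4
Reactants: 6 (5S)-9-methoxyspiro[4.5]deca-7,9-diene-1,6-dione
Product: 10 (5S,6S)-6-methyl-1,6-bis(triethylsilyloxy)spiro[4.5]deca-1,7-dien-9-one, via lithium enolate 7 (not isolated), via dimetalated carbinolate 8 (not isolated), via bis-silyl methoxydiene 9 (not isolated)
Conditions: LiN(SiMe3)2 (1.05 equiv), THF, −78 °C; MeMgBr (1.5 equiv), −78 → −30 °C; Et3SiOTf (3.5 equiv), 2,6-lutidine, −78 °C; then 0.1 M aqueous oxalic acid, THF, 0 °C
Reagents that add atoms: methylmagnesium bromide, C[Mg]Br; triethylsilyl trifluoromethanesulfonate, CC[Si](CC)(CC)OS(=O)(=O)C(F)(F)F; water, O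
Why: The only enolisable ketone is protected in situ as its enolate, then a chelation-controlled Grignard 1,2-addition follows in which magnesium bridges the C1 enolate oxygen and the C6 carbonyl on the ring-A face carrying C1, so methyl adds from the opposite face and C6–O ends cis to C1 (6S; this facial preference is an expectation, not a certainty); double O-silylation and selective enol-ether hydrolysis of the 2-methoxydiene then give the C9 enone.

Step 5
Reactants: 10 (5S,6S)-6-methyl-1,6-bis(triethylsilyloxy)spiro[4.5]deca-1,7-dien-9-one; 11 3-(benzyloxy)propanal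
Product: 15 (5S,6S,10E)-10-[3-(benzyloxy)propylidene]-6-methyl-1,6-bis(triethylsilyloxy)spiro[4.5]deca-1,7-dien-9-one, via lithium dienolate 12 (not isolated), via lithium aldolate 13 (not isolated), via aldol mesylate 14 (not isolated)
Conditions: LiN(i-Pr)2 (1.1 equiv), THF, −78 °C; 11; MeSO2Cl (1.5 equiv), −78 → 0 °C; DBU, rt
Reagents that add atoms: none
Why: Aldol condensation through the kinetic α′-enolate (C10 is the only enolisable position because C1 is masked and C6 is quaternary) followed by E1cB elimination of the mesylate; the alkene geometry is inconsequential and no new stereocentre survives.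

Step 6
Reactants: 15 (5S,6S,10E)-10-[3-(benzyloxy)propylidene]-6-methyl-1,6-bis(triethylsilyloxy)spiro[4.5]deca-1,7-dien-9-one
Product: 16 (5R,6S,10S)-10-(3-hydroxypropyl)-6-methyl-1,6-bis(triethylsilyloxy)spiro[4.5]dec-1-en-9-one
Conditions: H2 (1 atm), Pd/C (10 wt %), EtOAc, rt
Reagents that add atoms: none
Why: Heterogeneous catalytic hydrogenation saturates both C=C bonds of the cross-conjugated dienone and hydrogenolyses the benzyl ether; hydrogen reaches the exocyclic alkene from the ring-A face opposite the bulky C6 triethylsilyloxy group and C1, placing the C10 chain cis to C6–O and C1 (10S by CIP, the target arrangement), while the hindered silyl enol ether is not reduced.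

Step 7
Reactants: 16 (5R,6S,10S)-10-(3-hydroxypropyl)-6-methyl-1,6-bis(triethylsilyloxy)spiro[4.5]dec-1-en-9-one; 17 tetradecanoyl chloride
Product: 18 3-[(5R,6S,10S)-6-methyl-9-oxo-1,6-bis(triethylsilyloxy)spiro[4.5]dec-1-en-10-yl]propyl tetradecanoate
Conditions: pyridine, DMAP (5 mol %), CH2Cl2, 0 °C
Reagents that add atoms: none
Why: Nucleophilic acyl substitution at the only free hydroxyl group; no stereocentre is touched.

Step 8
Reactants: 18 3-[(5R,6S,10S)-6-methyl-9-oxo-1,6-bis(triethylsilyloxy)spiro[4.5]dec-1-en-10-yl]propyl tetradecanoate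
Product: 19 3-[(5R,6S,10S)-9-hydroxy-6-methyl-9-(prop-1-en-2-yl)-1,6-bis(triethylsilyloxy)spiro[4.5]dec-1-en-10-yl]propyl tetradecanoate (C9 epimers)
Conditions: CH2=C(CH3)MgBr (2.0 equiv), CeCl3 (2.2 equiv), THF, −78 °C; then H2O
Reagents that add atoms: isopropenylmagnesium bromide, CC(=C)[Mg]Br
Why: Organocerium 1,2-addition to the hindered ketone, chemoselective over the ester at −78 °C and non-basic so that C10 does not epimerise; the new C9 carbinol centre is formed as a mixture and is removed in step 15.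

Step 9
Reactants: 20 6-methylhept-5-en-2-one
Product: 22 6-methylhepta-1,5-dien-2-yl trifluoromethanesulfonate, via lithium enolate 21 (not isolated)
Conditions: LiN(i-Pr)2, THF, −78 °C; PhN(SO2CF3)2, −78 → 0 °C; then H2O
Reagents that add atoms: N-phenylbis(trifluoromethanesulfonimide), O=S(=O)(N(c1ccccc1)S(=O)(=O)C(F)(F)F)C(F)(F)F
Why: Kinetic deprotonation at the methyl group and O-triflation of the enolate (enol triflate formation); no stereocentre.

Step 10
Reactants: 22 6-methylhepta-1,5-dien-2-yl trifluoromethanesulfonate; 23 prop-2-enal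
Product: 24 (2E)-8-methyl-4-methylidenenona-2,7-dienal
Conditions: Pd(OAc)2 (5 mol %), PPh3 (10 mol %), Et3N, DMF, 60 °C
Reagents that add atoms: none
Why: Heck reaction of the vinyl triflate at the unsubstituted terminus of the enal; syn β-hydride elimination gives the (E)-alkene.

Step 11
Reactants: 24 (2E)-8-methyl-4-methylidenenona-2,7-dienal
Product: 25 ethyl (2Z,4E)-2-bromo-10-methyl-6-methylideneundeca-2,4,9-trienoate
Conditions: Ph3P=C(Br)CO2Et (1.2 equiv), CH2Cl2, rt
Reagents that add atoms: ethyl 2-bromo-2-(triphenyl-λ5-phosphanylidene)acetate, CCOC(=O)C(Br)=P(c1ccccc1)(c1ccccc1)c1ccccc1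
Why: Wittig olefination with a stabilised α-bromo ylide places the ester trans to the dienyl chain and hence bromine cis to it ((2Z); the minor (2E)-isomer is removed by chromatography).

Step 12
Reactants: 25 ethyl (2Z,4E)-2-bromo-10-methyl-6-methylideneundeca-2,4,9-trienoate
Product: 26 (2Z,4E)-2-bromo-10-methyl-6-methylideneundeca-2,4,9-trien-1-ol
Conditions: i-Bu2AlH (2.2 equiv), CH2Cl2, −78 °C; aqueous work-up
Reagents that add atoms: none
Why: 1,2-Reduction of the ester to the allylic alcohol by an aluminium hydride that leaves the vinyl bromide and the polyene untouched.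

Step 13
Reactants: 26 (2Z,4E)-2-bromo-10-methyl-6-methylideneundeca-2,4,9-trien-1-ol
Product: 27 {[(2Z,4E)-2-bromo-10-methyl-6-methylideneundeca-2,4,9-trien-1-yl]oxy}(tert-butyl)dimethylsilane
Conditions: t-BuMe2SiCl, imidazole, DMF, 0 °C
Reagents that add atoms: tert-butyldimethylsilyl chloride, CC(C)(C)[Si](C)(C)Cl
Why: O-Silylation of the primary allylic alcohol so that it survives the chromium oxidation in step 15.

Step 14
Reactants: 19 3-[(5R,6S,10S)-9-hydroxy-6-methyl-9-(prop-1-en-2-yl)-1,6-bis(triethylsilyloxy)spiro[4.5]dec-1-en-10-yl]propyl tetradecanoate (C9 epimers); 27 {[(2Z,4E)-2-bromo-10-methyl-6-methylideneundeca-2,4,9-trien-1-yl]oxy}(tert-butyl)dimethylsilane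
Product: 28 3-[(2S,5R,6S,10S)-2-[(2E,4E)-1-(tert-butyldimethylsilyloxy)-10-methyl-6-methylideneundeca-2,4,9-trien-2-yl]-9-hydroxy-6-methyl-1-oxo-9-(prop-1-en-2-yl)-6-(triethylsilyloxy)spiro[4.5]decan-10-yl]propyl tetradecanoate (C9 epimers)
Conditions: Pd2(dba)3 (2.5 mol %), P(t-Bu)3 (10 mol %), Bu3SnF (1.2 equiv), CsF (1.5 equiv), toluene, 85 °C
Reagents that add atoms: none
Why: Palladium-catalysed α-alkenylation of a ketone through its silyl enol ether (Kuwajima–Urabe-type coupling via the tin enolate; oxidative addition to zerovalent palladium and reductive elimination both retain the alkene geometry, so the ring ends cis to the dienyl chain); C1 is the sole enolate so the bond forms only at C2, on the face remote from the quaternary C6 centre, and the epimerisable C2 centre settles in the same trans arrangement (2S).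

Step 15
Reactants: 28 (coupled ketone, C9 epimers)
Product: 29 3-[(2S,5R,6S,9Z,10R)-2-[(2E,4E)-1-(tert-butyldimethylsilyloxy)-10-methyl-6-methylideneundeca-2,4,9-trien-2-yl]-6-methyl-1-oxo-9-(1-oxopropan-2-ylidene)-6-(triethylsilyloxy)spiro[4.5]decan-10-yl]propyl tetradecanoate
Conditions: [C5H5NH][CrO3Cl] (3 equiv), NaOAc, 4 Å MS, CH2Cl2, rt
Reagents that add atoms: pyridinium chlorochromate, [O-][Cr](=O)(=O)Cl.c1cc[nH+]cc1
Why: Dauben–Babler oxidative 1,3-transposition ([3,3]-shift of the tertiary allylic chromate ester, then oxidation of the primary chromate) gives the tetrasubstituted enal; in the chair-like transition state the methyl group avoids the branched C10, so the aldehyde ends cis to C10 ((9Z); the (9E)-isomer, if formed, is separated).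

Step 16
Reactants: 29 (silylated keto-enal)
Product: 30 3-[(2S,5R,6S,9Z,10R)-6-hydroxy-2-[(2E,4E)-1-hydroxy-10-methyl-6-methylideneundeca-2,4,9-trien-2-yl]-6-methyl-1-oxo-9-(1-oxopropan-2-ylidene)spiro[4.5]decan-10-yl]propyl tetradecanoate
Conditions: HF·pyridine, pyridine/THF, 0 °C → rt
Reagents that add atoms: none
Why: Fluoride cleavage of both silyl ethers under mildly acidic conditions, which avoids retro-aldol opening of the β-hydroxy ketone and leaves the ester and enal intact.

Step 17
Reactants: 30 (keto-enal diol)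
Product: 31 3-[(1R,2S,5S,6S,9Z,10R)-1,6-dihydroxy-2-[(2E,4E)-1-hydroxy-10-methyl-6-methylideneundeca-2,4,9-trien-2-yl]-6-methyl-9-(1-oxopropan-2-ylidene)spiro[4.5]decan-10-yl]propyl tetradecanoate (monomer)
Conditions: Me4NBH(OAc)3 (5 equiv), MeCN/AcOH 1:1, −35 °C; aqueous work-up
Reagents that add atoms: none
Why: Hydroxyl-directed reduction (Evans–Saksena type): the C6 hydroxyl exchanges onto boron and delivers hydride to the C1 ketone from the ring-B face carrying C6, giving the C1 alcohol anti to C6 and cis to the C2 side chain (1R), while the hindered conjugated aldehyde is not reduced at this temperature.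

Step 18
Reactants: 31 monomer (two molecules)
Product: 32 target CNP0458412.1
Conditions: neat, 2,6-di-tert-butyl-4-methylphenol (1 mol %), Ar, dark, 65 °C, 48 h; preparative HPLC
Reagents that add atoms: none
Why: Thermal intermolecular Diels–Alder homodimerisation in which the terminal 2-substituted 1,3-diene of one molecule adds to the terminal 1,1-disubstituted alkene of the other with ortho/para regiochemistry; the less congested transition state (bulky dienyl arm exo, homoprenyl endo) gives the target's relative configuration at the two new ring centres, but the remote cores barely differentiate the two faces, so the target is separated from its diastereomer by HPLC.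

**Compound list**

1 | 4-methoxyphenol | COc1ccc(O)cc1 | starting material
2 | 2-bromo-4-methoxyphenol | COc1ccc(O)c(Br)c1 | intermediate
3 | cyclobutanone | O=C1CCC1 | starting material
4 | lithium 2-lithio-4-methoxyphenoxide | COc1ccc([O-])c([Li])c1.[Li+] | intermediate (not isolated)
5 | 2-(1-hydroxycyclobutyl)-4-methoxyphenol | COc1ccc(O)c(c1)C1(O)CCC1 | intermediate
6 | (5S)-9-methoxyspiro[4.5]deca-7,9-diene-1,6-dione | COC1=C[C@]2(CCCC2=O)C(=O)C=C1 | intermediate
7 | lithium (5S)-9-methoxy-6-oxospiro[4.5]deca-1,7,9-trien-1-olate | COC1=C[C@]2(CCC=C2[O-])C(=O)C=C1.[Li+] | intermediate (not isolated)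
8 | lithium bromomagnesium (5S,6S)-9-methoxy-6-methylspiro[4.5]deca-1,7,9-triene-1,6-diolate (C6–O cis to C1) | COC1=C[C@]2(CCC=C2[O-])[C@@](C)([O-])C=C1.[Li+].[Mg+2].[Br-] | intermediate (not isolated)
9 | (5S,6S)-9-methoxy-6-methyl-1,6-bis(triethylsilyloxy)spiro[4.5]deca-1,7,9-triene | COC1=C[C@]2(CCC=C2O[Si](CC)(CC)CC)[C@@](C)(O[Si](CC)(CC)CC)C=C1 | intermediate (not isolated)
10 | (5S,6S)-6-methyl-1,6-bis(triethylsilyloxy)spiro[4.5]deca-1,7-dien-9-one | O=C1C[C@]2(CCC=C2O[Si](CC)(CC)CC)[C@@](C)(O[Si](CC)(CC)CC)C=C1 | intermediate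
11 | 3-(benzyloxy)propanal | O=CCCOCc1ccccc1 | starting material
12 | lithium cross-conjugated dienolate of 10 (C9–O, C9=C10) | [O-]C1=C[C@]2(CCC=C2O[Si](CC)(CC)CC)[C@@](C)(O[Si](CC)(CC)CC)C=C1.[Li+] | intermediate (not isolated)
13 | lithium aldolate of 10 and 11 (C10 and carbinol epimers) | O=C1C(C([O-])CCOCc3ccccc3)[C@]2(CCC=C2O[Si](CC)(CC)CC)[C@@](C)(O[Si](CC)(CC)CC)C=C1.[Li+] | intermediate (not isolated)
14 | methanesulfonate of the aldol adduct (epimers) | O=C1C(C(OS(C)(=O)=O)CCOCc3ccccc3)[C@]2(CCC=C2O[Si](CC)(CC)CC)[C@@](C)(O[Si](CC)(CC)CC)C=C1 | intermediate (not isolated)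
15 | (5S,6S,10E)-10-[3-(benzyloxy)propylidene]-6-methyl-1,6-bis(triethylsilyloxy)spiro[4.5]deca-1,7-dien-9-one | O=C1/C(=C/CCOCc3ccccc3)[C@]2(CCC=C2O[Si](CC)(CC)CC)[C@@](C)(O[Si](CC)(CC)CC)C=C1 | intermediate
16 | (5R,6S,10S)-10-(3-hydroxypropyl)-6-methyl-1,6-bis(triethylsilyloxy)spiro[4.5]dec-1-en-9-one (chain cis to C6–O and C1) | OCCC[C@@H]1C(=O)CC[C@](C)(O[Si](CC)(CC)CC)[C@@]12CCC=C2O[Si](CC)(CC)CC | intermediate
17 | tetradecanoyl chloride | CCCCCCCCCCCCCC(=O)Cl | starting material
18 | 3-[(5R,6S,10S)-6-methyl-9-oxo-1,6-bis(triethylsilyloxy)spiro[4.5]dec-1-en-10-yl]propyl tetradecanoate | CCCCCCCCCCCCCC(=O)OCCC[C@@H]1C(=O)CC[C@](C)(O[Si](CC)(CC)CC)[C@@]12CCC=C2O[Si](CC)(CC)CC | intermediate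
19 | 3-[(5R,6S,10S)-9-hydroxy-6-methyl-9-(prop-1-en-2-yl)-1,6-bis(triethylsilyloxy)spiro[4.5]dec-1-en-10-yl]propyl tetradecanoate (C9 epimers) | CCCCCCCCCCCCCC(=O)OCCC[C@@H]1C(O)(C(C)=C)CC[C@](C)(O[Si](CC)(CC)CC)[C@@]12CCC=C2O[Si](CC)(CC)CC | intermediate
20 | 6-methylhept-5-en-2-one | CC(=O)CCC=C(C)C | starting material
21 | lithium 6-methylhepta-1,5-dien-2-olate | C=C([O-])CCC=C(C)C.[Li+] | intermediate (not isolated)
22 | 6-methylhepta-1,5-dien-2-yl trifluoromethanesulfonate | C=C(OS(=O)(=O)C(F)(F)F)CCC=C(C)C | intermediate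
23 | prop-2-enal | C=CC=O | starting material
24 | (2E)-8-methyl-4-methylidenenona-2,7-dienal | O=C/C=C/C(=C)CCC=C(C)C | intermediate
25 | ethyl (2Z,4E)-2-bromo-10-methyl-6-methylideneundeca-2,4,9-trienoate | CCOC(=O)/C(Br)=C/C=C/C(=C)CCC=C(C)C | intermediate
26 | (2Z,4E)-2-bromo-10-methyl-6-methylideneundeca-2,4,9-trien-1-ol | OC/C(Br)=C/C=C/C(=C)CCC=C(C)C | intermediate
27 | {[(2Z,4E)-2-bromo-10-methyl-6-methylideneundeca-2,4,9-trien-1-yl]oxy}(tert-butyl)dimethylsilane | CC(C)(C)[Si](C)(C)OC/C(Br)=C/C=C/C(=C)CCC=C(C)C | intermediate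
28 | 3-[(2S,5R,6S,10S)-2-[(2E,4E)-1-(tert-butyldimethylsilyloxy)-10-methyl-6-methylideneundeca-2,4,9-trien-2-yl]-9-hydroxy-6-methyl-1-oxo-9-(prop-1-en-2-yl)-6-(triethylsilyloxy)spiro[4.5]decan-10-yl]propyl tetradecanoate (C9 epimers) | CCCCCCCCCCCCCC(=O)OCCC[C@@H]1C(O)(C(C)=C)CC[C@](C)(O[Si](CC)(CC)CC)[C@@]12CC[C@@H](/C(=C\C=C\C(=C)CCC=C(C)C)CO[Si](C)(C)C(C)(C)C)C2=O | intermediate
29 | 3-[(2S,5R,6S,9Z,10R)-2-[(2E,4E)-1-(tert-butyldimethylsilyloxy)-10-methyl-6-methylideneundeca-2,4,9-trien-2-yl]-6-methyl-1-oxo-9-(1-oxopropan-2-ylidene)-6-(triethylsilyloxy)spiro[4.5]decan-10-yl]propyl tetradecanoate | CCCCCCCCCCCCCC(=O)OCCC[C@@H]1/C(=C(/C)C=O)CC[C@](C)(O[Si](CC)(CC)CC)[C@@]12CC[C@@H](/C(=C\C=C\C(=C)CCC=C(C)C)CO[Si](C)(C)C(C)(C)C)C2=O | intermediate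
30 | 3-[(2S,5R,6S,9Z,10R)-6-hydroxy-2-[(2E,4E)-1-hydroxy-10-methyl-6-methylideneundeca-2,4,9-trien-2-yl]-6-methyl-1-oxo-9-(1-oxopropan-2-ylidene)spiro[4.5]decan-10-yl]propyl tetradecanoate | CCCCCCCCCCCCCC(=O)OCCC[C@@H]1/C(=C(/C)C=O)CC[C@](C)(O)[C@@]12CC[C@@H](/C(=C\C=C\C(=C)CCC=C(C)C)CO)C2=O | intermediate
31 | 3-[(1R,2S,5S,6S,9Z,10R)-1,6-dihydroxy-2-[(2E,4E)-1-hydroxy-10-methyl-6-methylideneundeca-2,4,9-trien-2-yl]-6-methyl-9-(1-oxopropan-2-ylidene)spiro[4.5]decan-10-yl]propyl tetradecanoate (monomer) | CCCCCCCCCCCCCC(=O)OCCC[C@@H]1/C(=C(/C)C=O)CC[C@](C)(O)[C@@]12CC[C@@H](/C(=C\C=C\C(=C)CCC=C(C)C)CO)[C@H]2O | intermediate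
32 | CNP0458412.1, Diels–Alder homodimer of 31 (configuration as in the SMILES) | CCCCCCCCCCCCCC(=O)OCCC[C@@H]1/C(=C(/C)C=O)CC[C@](C)(O)[C@@]12CC[C@@H](/C(=C\C=C\[C@@]1(CCC=C(C)C)CCC(CCC=C(C)C)=C[C@@H]1/C=C(/CO)[C@@H]1CC[C@]3([C@H](CCCOC(=O)CCCCCCCCCCCCC)/C(=C(/C)C=O)CC[C@]3(C)O)[C@@H]1O)CO)[C@H]2O | target

**Step count and risks**

Total step count: 18. Longest linear sequence: 13 steps (steps 1–8 and 14–18, from 4-methoxyphenol); the bromotriene 27 is made in 5 steps (9–13).

Three steps most likely to fail: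

Step 3. The enantioselective dearomative ring expansion is untested; over-oxidation to the quinone, ionisation of the benzylic carbinol, or low ee are possible. Fallback: separate the dearomatisation from the stereo-determining shift. From 5, PhI(OAc)2 in MeOH gives the quinone monoketal 2-(1-hydroxycyclobutyl)-4,4-dimethoxycyclohexa-2,5-dien-1-one F1 by a standard oxidation. A chiral BINOL-derived phosphoric acid (toluene, −40 °C) then ionises one methoxy group; the resulting methoxy-stabilised cation, paired with the chiral phosphate, undergoes the same 1,2-shift and returns to the route at 6.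

Step 14. Coupling a hindered silyl enol ether with a sensitive bromotriene may stall, give β-hydride elimination, or isomerise the product. Fallback with reversed polarity: from 19, N-bromosuccinimide converts the silyl enol ether into the α-bromo ketone 3-[(5R,6S,10S)-2-bromo-9-hydroxy-6-methyl-1-oxo-9-(prop-1-en-2-yl)-6-(triethylsilyloxy)spiro[4.5]decan-10-yl]propyl tetradecanoate F2. From 27, t-BuLi then ZnCl2 give [(2Z,4E)-1-(tert-butyldimethylsilyloxy)-10-methyl-6-methylideneundeca-2,4,9-trien-2-yl]zinc chloride F3. A NiCl2·glyme/bis(oxazoline)-catalysed stereoconvergent Negishi coupling of F2 with F3 then rejoins the route at 28.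

Step 18. The intermolecular cycloaddition has no facial control, so at best half of the exo adducts is the target, and competing cycloaddition modes or polymerisation may lower this further. Fallback with a temporary silicon tether: from 31, i-Pr2SiCl2 (0.5 equiv) and imidazole join the primary allylic hydroxyls of two molecules as the di(propan-2-yl)silanediyl bis-ether of 31 F4. Heating F4 in dilute toluene gives the silylene-bridged intramolecular cycloadduct F5 through a 13-membered tether ring that restricts the mutual orientation of diene and dienophile (its facial sense would have to be established experimentally). HF·pyridine then removes the bridge and gives 32.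

**Further compounds**

F1 | step 3 | 2-(1-hydroxycyclobutyl)-4,4-dimethoxycyclohexa-2,5-dien-1-one | COC1(OC)C=CC(=O)C(=C1)C1(O)CCC1
F2 | step 14 | 3-[(5R,6S,10S)-2-bromo-9-hydroxy-6-methyl-1-oxo-9-(prop-1-en-2-yl)-6-(triethylsilyloxy)spiro[4.5]decan-10-yl]propyl tetradecanoate (C2 and C9 epimers) | CCCCCCCCCCCCCC(=O)OCCC[C@@H]1C(O)(C(C)=C)CC[C@](C)(O[Si](CC)(CC)CC)[C@@]12CCC(Br)C2=O
F3 | step 14 | [(2Z,4E)-1-(tert-butyldimethylsilyloxy)-10-methyl-6-methylideneundeca-2,4,9-trien-2-yl]zinc chloride | CC(C)(C)[Si](C)(C)OC/C([Zn]Cl)=C/C=C/C(=C)CCC=C(C)C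
F4 | step 18 | di(propan-2-yl)silanediyl bis-ether linking the primary allylic oxygens of two molecules of 31 | CCCCCCCCCCCCCC(=O)OCCC[C@@H]1/C(=C(/C)C=O)CC[C@](C)(O)[C@@]12CC[C@@H](/C(=C\C=C\C(=C)CCC=C(C)C)CO[Si](C(C)C)(C(C)C)OC/C(=C/C=C/C(=C)CCC=C(C)C)[C@@H]3CC[C@]4([C@H](CCCOC(=O)CCCCCCCCCCCCC)/C(=C(/C)C=O)CC[C@]4(C)O)[C@@H]3O)[C@H]2O
F5 | step 18 | silylene-bridged Diels–Alder adduct (32 with its two primary allylic oxygens joined through Si(i-Pr)2) | CCCCCCCCCCCCCC(=O)OCCC[C@@H]1/C(=C(/C)C=O)CC[C@](C)(O)[C@@]12CC[C@@H](/C(=C\C=C\[C@@]1(CCC=C(C)C)CCC(CCC=C(C)C)=C[C@@H]1/C=C(/CO[Si]4(C(C)C)C(C)C)[C@@H]1CC[C@]3([C@H](CCCOC(=O)CCCCCCCCCCCCC)/C(=C(/C)C=O)CC[C@]3(C)O)[C@@H]1O)CO4)[C@H]2O
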